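Assumption: The target is taken as drawn, 3,8-dihydroxy-5,6,7-trimethoxy-2-(4-methoxyphenyl)-4H-chromen-4-one, which has no stereocentre. Compounds 1, 12 and 13 and the simple reagents named on the reagent lines are taken to be commercial.

## The problem

The target (22) is a flavonol: a benzene ring A is fused through C4a–C8a to the pyranone ring C, which carries the 4-methoxyphenyl ring B at C2 and a hydroxyl at C3. There is no stereocentre, so nothing in the structure has to control anything else in space; the task is regiochemical and sits on a fully substituted ring A. C4a bears the acyl carbon C4, C8a bears the ring oxygen O1, and C5 to C8 each bear an oxygen, of which three are methylated and only O8 is free. O3 must also end free, although O5, the least nucleophilic oxygen because of its hydrogen bond to C4=O, must end methylated. The ether at O5 is also the one most easily cleaved by Lewis acids, so O8 cannot be uncovered by a late demethylation and the distinction between O5 and O8 has to be built in. The 8-hydroxy-5-methoxy ring, and still more any 5,8-dihydroxy intermediate, is a hydroquinone that air oxidises to the 5,8-quinone in base; in hot strong acid a 5-hydroxyflavone can open and reclose ring C on the other oxygen (Wessely–Moser rearrangement), which would exchange the C6 and C8 substituents. The usual flavonol closure, Algar–Flynn–Oyamada oxidation of a 2'-hydroxychalcone, diverts to aurones when the 6'-position is substituted, as it is here, so O3 is best brought in with the carbon chain. The enabling feature is that C4a and C8a are neighbours, one bearing carbon and one oxygen, flanked by oxygen-bearing C5 and C8 with two identical methoxy groups behind them: if O5 and O8 carry the same protecting group, ring A is the adduct of a mirror-symmetric tetraoxygenated benzyne with the O–C(=O) unit of a carboxylic acid.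

## Retrosynthesis

**22 from 21.** The two oxygens that must end free, O3 and O8, are cut back to benzyl ethers, so that one hydrogenolysis of 21 finishes the synthesis. Benzyl is chosen for both because it survives acid, base and fluoride and leaves under neutral conditions that do not touch the methyl ethers or the oxidation-prone product. The forward step only has to spare the tetrasubstituted C2=C3 bond of the chromenone.

**21 from 20 from 19.** The O5–methyl bond and then the O8–benzyl bond are cut, which leads to the 5,8-dihydroxyflavone 19. In 19 the two phenols differ through the hydrogen bond of 5-OH to C4=O: the free 8-OH is benzylated first (20), then the chelated 5-OH is methylated under forcing conditions (21). The reverse tactic, selective dealkylation, would strike O5 rather than O8, and a direct selective methylation of O5 is not possible. The forward steps need an inert atmosphere because 19 is a hydroquinone.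

**19 from 18 from 17.** Two acetal O–C bonds are cut (19 to the bis-methoxymethyl ether 18), then the O1–C2 bond with two hydrogens restored, which opens ring C to the 2'-hydroxy-α-benzyloxychalcone 17. An Algar–Flynn–Oyamada closure of an unoxygenated chalcone would save the benzyloxy acid, but the 6'-substituent would steer it to the aurone; with O3 already in place as a benzyl ether, a plain oxidative cyclisation suffices. The forward step needs the acetal at O5 to stay until the ring is closed, since a free 6'-phenol would close in competition and give the 5,6-dihydroxy-7,8-dimethoxy isomer.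

**17 from 11 and 15.** Cutting O1–C8a and C4–C4a together is the key disconnection: the aryne 16 released from the silyl triflate 11 inserts into the C–O bond of the acid 15. A Friedel–Crafts or Fries acylation would instead need a pentaoxygenated phenol that is already unsymmetrical, and a Lewis acid that strips acetals and ortho ethers. An aryllithium with an activated acid derivative would need a further, distinct protecting group on O1. With the aryne, the ring oxygen and the acyl carbon arrive in one event on two adjacent carbons of a ring that is symmetric at that moment, so there is no orientation to control, and the precursors shrink to a symmetric benzene derivative and a cinnamic acid. The forward reaction must let the acyl shift in the aryl anion outrun its protonation.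

**11 from 9 from 8 from 7.** The C–Si and O–triflyl bonds are cut back to the ortho-bromophenol 8 through its silyl ether 9 (bromine–lithium exchange, retro-Brook shift, triflation). The C–Br bond is cut back to phenol 7, whose only ring C–H is the one to be brominated.

**7 from 4 from 3 from 1.** The phenol C–O bond of 7 is cut back to the bis-acetal 4 (directed ortho-metalation, borylation, oxidation); the two ring C–H bonds of 4 are equivalent, so only one phenol can form. 4 comes from 2,3-dimethoxyhydroquinone 3, and 3 from commercial 2,3-dimethoxyphenol 1 by para-oxidation to quinone 2 and reduction.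

**15 from 12 and 13.** The Cα=Cβ bond of the acid (the later C3=C2) is cut to 4-methoxybenzaldehyde 12 and methyl 2-(benzyloxy)acetate 13. Aldol condensation and saponification through ester 14 give the thermodynamically preferred Z acid; the geometry is erased later anyway.

## Roads not taken

Alternative 1: C4a–C4, C4–C3 and O1–C2 are cut at once. The ortho-iodophenol 2-(benzyloxy)-6-iodo-3,4,5-trimethoxyphenol A1, the alkyne 1-ethynyl-4-methoxybenzene A2 and carbon monoxide A3 would combine under a palladium catalyst such as PdCl2(PPh3)2 with an amine base. Carbonylative coupling of A1 with A2 and A3 is followed by 6-endo addition of the phenol to the acyl alkyne, giving 8-(benzyloxy)-5,6,7-trimethoxy-2-(4-methoxyphenyl)-4H-chromen-4-one A4.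
- Merits: three bonds and ring C are made in the key step, against two bonds and no ring in the chosen plan. A2 and A3 are simple commercial partners. The ring A pattern is final from the outset, so no 5,8-dihydroxy intermediate is needed.
- Weak points: A4 has no oxygen at C3, so a C3 hydroxylation of a polyoxygenated flavone has to follow. A1 is a hexasubstituted benzene with no symmetry, so O8 and O5 must be told apart without the chelation handle. Oxidative addition of zerovalent palladium into an electron-rich, doubly ortho-substituted aryl iodide is slow. Non-carbonylative coupling (to a benzofuran) and 5-exo closure (to an aurone) compete.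
- Comparison: this road is better in convergence at the key step. The chosen plan sets against it a symmetric aryne precursor made from a symmetric hydroquinone and an O3 that arrives with the acid.

Alternative 2: C3–C4 is cut. The racemic dialdehyde 3-(benzyloxy)-4,5,6-trimethoxy-2-[1-(4-methoxyphenyl)-2-oxoethoxy]benzaldehyde A5 would be treated with a triazolium-derived carbene. The aryl aldehyde becomes the acyl anion equivalent and adds to the aliphatic aldehyde, closing ring C as racemic trans-8-(benzyloxy)-3-hydroxy-5,6,7-trimethoxy-2-(4-methoxyphenyl)chroman-4-one A6. Dehydrogenation of A6 and debenzylation would follow.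
- Merits: the conditions are mild and metal-free. O3 and the C4 ketone are set directly, and ring C closes in the key step.
- Weak points: A5 needs the O1–C2 ether from a phenol flanked on both sides and a secondary benzylic electrophile. Its aliphatic aldehyde has a C–H activated by both aryl and aryloxy, so it can enolise, undergo aldol reaction and eliminate the phenoxide. The hindered, electron-rich aryl aldehyde is a reluctant acyl donor, so the donor and acceptor roles may invert. The two stereocentres of A6 are made only to be destroyed. Ring A of A5 is again unsymmetrical.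
- Comparison: it equals the chosen plan in delivering O3, but needs more steps to reach the key precursor and gains nothing from the symmetry of ring A.

Alternative 3: O1–C8a is cut. The diketone 2-(benzyloxy)-1-(4-methoxyphenyl)-3-(2,3,4,5-tetramethoxyphenyl)propane-1,3-dione A7 would be oxidised with (NH4)2Ce(NO3)6, which removes the two para-related methyl groups and raises ring A to the acylquinone level. The enol oxygen of the diketone then adds to C8a, and tautomerisation gives 3-(benzyloxy)-5,8-dihydroxy-6,7-dimethoxy-2-(4-methoxyphenyl)-4H-chromen-4-one A8, which is the same compound as 19.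
- Merits: it joins the chosen end game at 19, needs no aryne and no protecting group on ring A, and is probably shorter. In step count it is at least as good as the chosen plan.
- Weak points: oxidative demethylation of the 2,3,4,5-tetramethoxyaryl ketone A7 is not regiodefined. The para-quinone wanted competes with ortho-quinones from adjacent methoxy pairs, and one of the methoxy groups to be lost is ortho to the deactivating acyl group. Tetravalent cerium can also attack the enolisable α-benzyloxy diketone and the anisyl ring. A8 is a hydroquinone and is itself oxidised further by any excess oxidant.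
- Comparison: the chosen plan sets against the shorter sequence the fact that protecting groups, not an oxidant, decide which two oxygens are unmasked, and that no strong oxidant meets the electron-rich rings.

Key step: step 8

## Route

Step 1
Reactants: 1 2,3-dimethoxyphenol
Product: 3 2,3-dimethoxybenzene-1,4-diol, via 2,3-dimethoxy-1,4-benzoquinone 2 (not isolated)
Conditions: (KO3S)2NO (2.2 equiv), KH2PO4 buffer, H2O/acetone, 0 °C to rt; extract into EtOAc, then aq Na2S2O4, rt, Ar
Reagents that add atoms: potassium nitrosodisulfonate, [K+].[K+].[O]N(S(=O)(=O)[O-])S(=O)(=O)[O-]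
Why: Teuber oxidation of a phenol with a free para position gives the para-quinone 2, the new oxygen coming from the nitroxyl radical; dithionite reduction of the quinone in the extract gives the hydroquinone, which is used at once because it is air-sensitive.

Step 2
Reactants: 3 2,3-dimethoxybenzene-1,4-diol
Product: 4 1,4-bis(methoxymethoxy)-2,3-dimethoxybenzene
Conditions: NaH (2.4 equiv), DMF, 0 °C, Ar; MOMCl (2.4 equiv), 0 °C to rt
Reagents that add atoms: chloromethyl methyl ether, COCCl
Why: Williamson-type O-alkylation of both phenoxides with the reactive α-chloro ether; the acetal is chosen because it directs the lithiation of step 3 and is later removed by acid without touching benzyl or methyl ethers.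

Step 3
Reactants: 4 1,4-bis(methoxymethoxy)-2,3-dimethoxybenzene
Product: 7 3,4-dimethoxy-2,5-bis(methoxymethoxy)phenol, via aryllithium 5 (not isolated), via lithium aryltrimethoxyborate 6 (not isolated)
Conditions: n-BuLi (1.1 equiv), TMEDA, THF, −78 to 0 °C; B(OMe)3, −78 °C to rt; 30% H2O2, aq NaOH, 0 °C; NH4Cl work-up
Reagents that add atoms: hydrogen peroxide, OO (n-butyllithium, [Li]CCCC, and trimethyl borate, COB(OC)OC, leave atoms only in 5 and 6)
Why: Directed ortho-metalation next to the coordinating acetal, borylation and oxidative 1,2-migration from boron to oxygen; the two ring C–H bonds of 4 are equivalent by symmetry, so one phenol should result.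

Step 4
Reactants: 7 3,4-dimethoxy-2,5-bis(methoxymethoxy)phenol
Product: 8 2-bromo-4,5-dimethoxy-3,6-bis(methoxymethoxy)phenol
Conditions: NBS (1.0 equiv), CH2Cl2, −78 to 0 °C, dark
Reagents that add atoms: N-bromosuccinimide, O=C1CCC(=O)N1Br
Why: Electrophilic aromatic bromination at the only unsubstituted ring carbon, which is ortho to the free phenol; low temperature and an anhydrous medium are chosen to disfavour oxidation of the electron-rich phenol.

Step 5
Reactants: 8 2-bromo-4,5-dimethoxy-3,6-bis(methoxymethoxy)phenol
Product: 9 [2-bromo-4,5-dimethoxy-3,6-bis(methoxymethoxy)phenoxy]trimethylsilane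
Conditions: HMDS (excess), THF, 70 °C; evaporate, use crude
Reagents that add atoms: hexamethyldisilazane, C[Si](C)(C)N[Si](C)(C)C
Why: O-silylation of the phenol with hexamethyldisilazane, whose only by-product is ammonia, so the moisture-sensitive silyl ether can be carried on after evaporation.

Step 6
Reactants: 9 [2-bromo-4,5-dimethoxy-3,6-bis(methoxymethoxy)phenoxy]trimethylsilane
Product: 11 3,6-bis(methoxymethoxy)-4,5-dimethoxy-2-(trimethylsilyl)phenyl trifluoromethanesulfonate, via lithium 2-silylphenoxide 10 (not isolated)
Conditions: n-BuLi (1.1 equiv), THF, −100 to −78 °C; Tf2O (1.2 equiv), −100 °C to rt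
Reagents that add atoms: trifluoromethanesulfonic anhydride, O=S(=O)(OS(=O)(=O)C(F)(F)F)C(F)(F)F (n-butyllithium, [Li]CCCC, leaves lithium only in 10)
Why: Bromine–lithium exchange gives an aryllithium ortho to the silyloxy group, which undergoes the retro-Brook 1,3-shift of silicon from oxygen to carbon; the lithium phenoxide 10 is then O-triflated, the standard way from ortho-bromophenols to ortho-silylaryl triflates.

Step 7
Reactants: 12 4-methoxybenzaldehyde, 13 methyl 2-(benzyloxy)acetate
Product: 15 (Z)-2-(benzyloxy)-3-(4-methoxyphenyl)prop-2-enoic acid, via methyl (Z)-2-(benzyloxy)-3-(4-methoxyphenyl)prop-2-enoate 14 (not isolated)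
Conditions: t-BuOK (1.2 equiv), THF, −20 °C to rt; then aq KOH, MeOH, 50 °C; HCl to pH 2, crystallise
Reagents that add atoms: potassium hydroxide, [K+].[OH-] (supplies the carboxyl oxygen on saponification of 14)
Why: Claisen-type aldol condensation of an alkoxyacetate enolate with a non-enolisable aryl aldehyde, followed by elimination and saponification in the same pot; the Z isomer, with aryl and carboxyl trans, is the thermodynamic one and should crystallise as the acid.

Step 8
Reactants: 11 3,6-bis(methoxymethoxy)-4,5-dimethoxy-2-(trimethylsilyl)phenyl trifluoromethanesulfonate, 15 (Z)-2-(benzyloxy)-3-(4-methoxyphenyl)prop-2-enoic acid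
Product: 17 (Z)-2-(benzyloxy)-1-[2-hydroxy-4,5-dimethoxy-3,6-bis(methoxymethoxy)phenyl]-3-(4-methoxyphenyl)prop-2-en-1-one, via 3,6-bis(methoxymethoxy)-4,5-dimethoxybenzyne 16 (not isolated)
Conditions: 15 (1.0 equiv), CsF (5 equiv), THF, rt, then 11 (1.5 equiv), sealed tube, 125 °C, Ar
Reagents that add atoms: none
Why: Fluoride attacks silicon in 11 and triflate leaves, releasing the aryne 16 at low stationary concentration. The cesium carboxylate of 15 adds through oxygen to one aryne carbon, and the aryl anion so formed attacks the carbonyl of the new aryl ester through a four-membered alkoxide that opens to the ortho-acyl phenoxide; this forms O1–C8a and C4–C4a, one acid oxygen becoming O1 and the other remaining as C4=O. The closest known reaction type is the fluoride-induced insertion of arynes into the C–O bond of carboxylic acids to give ortho-hydroxyaryl ketones, known for aryl, alkyl and α,β-unsaturated acids and for alkoxy-substituted arynes; its second stage is an anionic Fries-type 1,3-acyl shift. No ring is closed and no stereocentre is made; the Z double bond is the thermodynamic isomer and is erased in step 9. The step needs no regiocontrol because both groups beside the triple bond are the same acetal ether, so either orientation of addition gives 17; the inductive pull of these two oxygens also activates the crowded aryne towards the small carboxylate oxygen. It does need the acyl shift to outrun protonation of the aryl anion, which is secured by having the acid fully as its cesium salt before the aryne appears, by the high temperature and by the intramolecular nature of the shift. Further arylation of the product is held back because its phenoxide is chelated to the ketone and flanked on both sides. The α-benzyloxy and 4-methoxyphenyl donors lower the electrophilicity of the β-carbon, so the phenoxide is not expected to add to the enone; any material that did close would be dehydrogenated to the same flavone 18 in step 9.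

Step 9
Reactants: 17 (Z)-2-(benzyloxy)-1-[2-hydroxy-4,5-dimethoxy-3,6-bis(methoxymethoxy)phenyl]-3-(4-methoxyphenyl)prop-2-en-1-one
Product: 18 3-(benzyloxy)-6,7-dimethoxy-5,8-bis(methoxymethoxy)-2-(4-methoxyphenyl)-4H-chromen-4-one
Conditions: I2 (10 mol%), DMSO, 110 °C, Ar; aq Na2S2O3 work-up
Reagents that add atoms: none
Why: Iodine-catalysed oxidative cyclisation of a 2'-hydroxychalcone: the only free phenol adds 6-endo to the iodine-activated enol ether double bond, HI is lost to give C2=C3, and DMSO reoxidises HI to I2. The electron-rich double bond should react faster than the acetals are cleaved at the low stationary HI concentration, and benzyl ethers are routinely carried through these conditions.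

Step 10
Reactants: 18 3-(benzyloxy)-6,7-dimethoxy-5,8-bis(methoxymethoxy)-2-(4-methoxyphenyl)-4H-chromen-4-one
Product: 19 3-(benzyloxy)-5,8-dihydroxy-6,7-dimethoxy-2-(4-methoxyphenyl)-4H-chromen-4-one
Conditions: conc. HCl (cat.), degassed MeOH/THF, 50 °C, Ar; work-up with a trace of Na2S2O4
Reagents that add atoms: none
Why: Acid-catalysed acetal exchange removes both methoxymethyl groups as dimethoxymethane while benzyl and methyl ethers stay; the acid is far too mild for ring opening of the Wessely–Moser type, and air is excluded because the product is a hydroquinone.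

Step 11
Reactants: 19 3-(benzyloxy)-5,8-dihydroxy-6,7-dimethoxy-2-(4-methoxyphenyl)-4H-chromen-4-one
Product: 20 3,8-bis(benzyloxy)-5-hydroxy-6,7-dimethoxy-2-(4-methoxyphenyl)-4H-chromen-4-one
Conditions: BnBr (1.05 equiv), K2CO3 (1.1 equiv), degassed DMF, rt, Ar
Reagents that add atoms: benzyl bromide, BrCc1ccccc1
Why: Williamson alkylation that discriminates between the two phenols: 8-OH is free and is deprotonated and alkylated first, whereas 5-OH is held in a hydrogen bond to C4=O and reacts only under forcing conditions; this is the usual order of reactivity in 5-hydroxyflavones.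

Step 12
Reactants: 20 3,8-bis(benzyloxy)-5-hydroxy-6,7-dimethoxy-2-(4-methoxyphenyl)-4H-chromen-4-one
Product: 21 3,8-bis(benzyloxy)-5,6,7-trimethoxy-2-(4-methoxyphenyl)-4H-chromen-4-one
Conditions: MeI (5 equiv), K2CO3 (3 equiv), DMF, 50 °C
Reagents that add atoms: iodomethane, CI
Why: O-methylation of the chelated 5-hydroxyl with excess methyl iodide and heat; every other oxygen is already capped, so no selectivity is required.

Step 13
Reactants: 21 3,8-bis(benzyloxy)-5,6,7-trimethoxy-2-(4-methoxyphenyl)-4H-chromen-4-one
Product: 22 3,8-dihydroxy-5,6,7-trimethoxy-2-(4-methoxyphenyl)-4H-chromen-4-one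
Conditions: H2 (1 atm), 10% Pd/C, EtOAc/MeOH, rt; filter and concentrate under Ar
Reagents that add atoms: none
Why: Catalytic hydrogenolysis cleaves both benzyl ethers at O3 and O8 under neutral conditions; the tetrasubstituted C2=C3 bond of the chromenone, a vinylogous ester, is not expected to be reduced at atmospheric pressure.

## Compound list

1 | 2,3-dimethoxyphenol | COc1cccc(O)c1OC | starting material
2 | 2,3-dimethoxy-1,4-benzoquinone | COC1=C(OC)C(=O)C=CC1=O | intermediate (not isolated)
3 | 2,3-dimethoxybenzene-1,4-diol | COc1c(O)ccc(O)c1OC | intermediate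
4 | 1,4-bis(methoxymethoxy)-2,3-dimethoxybenzene | COCOc1ccc(OCOC)c(OC)c1OC | intermediate
5 | [3,4-dimethoxy-2,5-bis(methoxymethoxy)phenyl]lithium | [Li]c1cc(OCOC)c(OC)c(OC)c1OCOC | intermediate (not isolated)
6 | lithium [3,4-dimethoxy-2,5-bis(methoxymethoxy)phenyl]trimethoxyborate | [Li+].CO[B-](OC)(OC)c1cc(OCOC)c(OC)c(OC)c1OCOC | intermediate (not isolated)
7 | 3,4-dimethoxy-2,5-bis(methoxymethoxy)phenol | Oc1cc(OCOC)c(OC)c(OC)c1OCOC | intermediate
8 | 2-bromo-4,5-dimethoxy-3,6-bis(methoxymethoxy)phenol | Oc1c(Br)c(OCOC)c(OC)c(OC)c1OCOC | intermediate
9 | [2-bromo-4,5-dimethoxy-3,6-bis(methoxymethoxy)phenoxy]trimethylsilane | C[Si](C)(C)Oc1c(Br)c(OCOC)c(OC)c(OC)c1OCOC | intermediate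
10 | lithium 4,5-dimethoxy-3,6-bis(methoxymethoxy)-2-(trimethylsilyl)phenolate | [Li+].[O-]c1c([Si](C)(C)C)c(OCOC)c(OC)c(OC)c1OCOC | intermediate (not isolated)
11 | 3,6-bis(methoxymethoxy)-4,5-dimethoxy-2-(trimethylsilyl)phenyl trifluoromethanesulfonate | COCOc1c(OC)c(OC)c(OCOC)c(OS(=O)(=O)C(F)(F)F)c1[Si](C)(C)C | intermediate
12 | 4-methoxybenzaldehyde | COc1ccc(C=O)cc1 | starting material
13 | methyl 2-(benzyloxy)acetate | COC(=O)COCc1ccccc1 | starting material
14 | methyl (Z)-2-(benzyloxy)-3-(4-methoxyphenyl)prop-2-enoate | COC(=O)/C(OCc1ccccc1)=C/c1ccc(OC)cc1 | intermediate (not isolated)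
15 | (Z)-2-(benzyloxy)-3-(4-methoxyphenyl)prop-2-enoic acid | OC(=O)/C(OCc1ccccc1)=C/c1ccc(OC)cc1 | intermediate
16 | 3,6-bis(methoxymethoxy)-4,5-dimethoxybenzyne | COCOC1=C(OC)C(OC)=C(OCOC)C#C1 | intermediate (not isolated)
17 | (Z)-2-(benzyloxy)-1-[2-hydroxy-4,5-dimethoxy-3,6-bis(methoxymethoxy)phenyl]-3-(4-methoxyphenyl)prop-2-en-1-one | COCOc1c(O)c(C(=O)/C(OCc2ccccc2)=C/c2ccc(OC)cc2)c(OCOC)c(OC)c1OC | intermediate
18 | 3-(benzyloxy)-6,7-dimethoxy-5,8-bis(methoxymethoxy)-2-(4-methoxyphenyl)-4H-chromen-4-one | COc1ccc(-c2oc3c(OCOC)c(OC)c(OC)c(OCOC)c3c(=O)c2OCc2ccccc2)cc1 | intermediate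
19 | 3-(benzyloxy)-5,8-dihydroxy-6,7-dimethoxy-2-(4-methoxyphenyl)-4H-chromen-4-one | COc1ccc(-c2oc3c(O)c(OC)c(OC)c(O)c3c(=O)c2OCc2ccccc2)cc1 | intermediate
20 | 3,8-bis(benzyloxy)-5-hydroxy-6,7-dimethoxy-2-(4-methoxyphenyl)-4H-chromen-4-one | COc1ccc(-c2oc3c(OCc4ccccc4)c(OC)c(OC)c(O)c3c(=O)c2OCc2ccccc2)cc1 | intermediate
21 | 3,8-bis(benzyloxy)-5,6,7-trimethoxy-2-(4-methoxyphenyl)-4H-chromen-4-one | COc1ccc(-c2oc3c(OCc4ccccc4)c(OC)c(OC)c(OC)c3c(=O)c2OCc2ccccc2)cc1 | intermediate
22 | 3,8-dihydroxy-5,6,7-trimethoxy-2-(4-methoxyphenyl)-4H-chromen-4-one | COc1ccc(-c2oc3c(O)c(OC)c(OC)c(OC)c3c(=O)c2O)cc1 | target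

## Step count and risks

Total step count: 13. Longest linear sequence: 12 steps (steps 1 to 6 and 8 to 13, from 1); the acid branch contributes step 7.

**Step 8 (key step).** The most likely failure is protonation of the aryl anion before it reaches the ester carbonyl, which stops the sequence at simple O-arylation. The four-membered transition state has an acetal oxygen next to the anionic carbon and is crowded. Arylation of the product phenoxide by a second aryne is the other drain.
Fallback: it sets out from 8 (with 15) and returns at 17. Phenol 8 is esterified with 15 (carbodiimide, DMAP) to 2-bromo-4,5-dimethoxy-3,6-bis(methoxymethoxy)phenyl (Z)-2-(benzyloxy)-3-(4-methoxyphenyl)prop-2-enoate F1. Bromine–lithium exchange with t-BuLi (2 equiv) in THF/Et2O at −100 °C then triggers the exchange-induced anionic Fries rearrangement, in which the aryllithium attacks the neighbouring ester and the same four-membered alkoxide opens to the phenoxide of 17. The same two bonds are made, stepwise and without an aryne.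

**Step 9.** The acetal at O5 (the 6'-position of the chalcone) may be lost to traces of HI before ring C is closed; either phenol could then close, which would scramble the substitution of ring A. Any unmasked hydroquinone could also be oxidised by iodine. Material that loses an acetal only after closure converges in step 10.
Fallback: it sets out from 17 and returns at 18. Closure and dehydrogenation are separated and kept non-acidic. NaOAc in refluxing EtOH effects oxa-Michael closure to racemic trans-3-(benzyloxy)-6,7-dimethoxy-5,8-bis(methoxymethoxy)-2-(4-methoxyphenyl)chroman-4-one F2 (one enantiomer drawn; both centres are erased). DDQ in dioxane at 90 °C then dehydrogenates F2 to 18.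

**Step 11.** The hydroquinone may be oxidised by air to the 5,8-quinone once deprotonated, and O5 may be alkylated as well if base or halide is in excess.
Fallback: it sets out from 18 and returns at 22, and never passes through a free hydroquinone. MgBr2·OEt2 in Et2O/CH2Cl2 at rt, chelated between C4=O and O5, cleaves only the peri acetal to give 3-(benzyloxy)-5-hydroxy-6,7-dimethoxy-8-(methoxymethoxy)-2-(4-methoxyphenyl)-4H-chromen-4-one F3. Methylation (MeI, K2CO3, DMF, 50 °C) gives 3-(benzyloxy)-5,6,7-trimethoxy-8-(methoxymethoxy)-2-(4-methoxyphenyl)-4H-chromen-4-one F4. HCl in MeOH gives 3-(benzyloxy)-8-hydroxy-5,6,7-trimethoxy-2-(4-methoxyphenyl)-4H-chromen-4-one F5, and hydrogenolysis over Pd/C gives 22.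

**Step 4.** N-bromosuccinimide may oxidise the pentaoxygenated phenol, a para-alkoxyphenol, towards a quinone instead of brominating the ring. The same bypass also covers an incomplete silyl migration or a sluggish triflation of the hindered phenoxide in step 6.
Fallback: it sets out from 7 and returns at 11, replacing steps 4 to 6. Phenol 7 is carbamoylated (ClC(O)NEt2, NaH, THF) to 3,4-dimethoxy-2,5-bis(methoxymethoxy)phenyl diethylcarbamate F6. Directed ortho-metalation (s-BuLi, TMEDA, THF, −78 °C; the one free C–H lies between the carbamate and an acetal) and quenching with Me3SiCl at −78 °C give 4,5-dimethoxy-3,6-bis(methoxymethoxy)-2-(trimethylsilyl)phenyl diethylcarbamate F7. LiAlH4 in THF at 0 °C removes the carbamate to give 4,5-dimethoxy-3,6-bis(methoxymethoxy)-2-(trimethylsilyl)phenol F8, and Tf2O with pyridine in CH2Cl2 at 0 °C gives 11.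

## Further compounds

F1 | step 8 | 2-bromo-4,5-dimethoxy-3,6-bis(methoxymethoxy)phenyl (Z)-2-(benzyloxy)-3-(4-methoxyphenyl)prop-2-enoate | COCOc1c(OC)c(OC)c(OCOC)c(Br)c1OC(=O)/C(OCc1ccccc1)=C/c1ccc(OC)cc1
F2 | step 9 | trans-3-(benzyloxy)-6,7-dimethoxy-5,8-bis(methoxymethoxy)-2-(4-methoxyphenyl)chroman-4-one (racemate, one enantiomer drawn) | O=C1[C@@H](OCc2ccccc2)[C@H](c2ccc(OC)cc2)Oc2c(OCOC)c(OC)c(OC)c(OCOC)c21
F3 | step 11 | 3-(benzyloxy)-5-hydroxy-6,7-dimethoxy-8-(methoxymethoxy)-2-(4-methoxyphenyl)-4H-chromen-4-one | COc1ccc(-c2oc3c(OCOC)c(OC)c(OC)c(O)c3c(=O)c2OCc2ccccc2)cc1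
F4 | step 11 | 3-(benzyloxy)-5,6,7-trimethoxy-8-(methoxymethoxy)-2-(4-methoxyphenyl)-4H-chromen-4-one | COc1ccc(-c2oc3c(OCOC)c(OC)c(OC)c(OC)c3c(=O)c2OCc2ccccc2)cc1
F5 | step 11 | 3-(benzyloxy)-8-hydroxy-5,6,7-trimethoxy-2-(4-methoxyphenyl)-4H-chromen-4-one | COc1ccc(-c2oc3c(O)c(OC)c(OC)c(OC)c3c(=O)c2OCc2ccccc2)cc1
F6 | step 4 | 3,4-dimethoxy-2,5-bis(methoxymethoxy)phenyl diethylcarbamate | CCN(CC)C(=O)Oc1cc(OCOC)c(OC)c(OC)c1OCOC
F7 | step 4 | 4,5-dimethoxy-3,6-bis(methoxymethoxy)-2-(trimethylsilyl)phenyl diethylcarbamate | CCN(CC)C(=O)Oc1c([Si](C)(C)C)c(OCOC)c(OC)c(OC)c1OCOC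
F8 | step 4 | 4,5-dimethoxy-3,6-bis(methoxymethoxy)-2-(trimethylsilyl)phenol | Oc1c([Si](C)(C)C)c(OCOC)c(OC)c(OC)c1OCOC
A1 | alternative 1 | 2-(benzyloxy)-6-iodo-3,4,5-trimethoxyphenol | Oc1c(I)c(OC)c(OC)c(OC)c1OCc1ccccc1
A2 | alternative 1 | 1-ethynyl-4-methoxybenzene | C#Cc1ccc(OC)cc1
A3 | alternative 1 | carbon monoxide | [C-]#[O+]
A4 | alternative 1 | 8-(benzyloxy)-5,6,7-trimethoxy-2-(4-methoxyphenyl)-4H-chromen-4-one | COc1ccc(-c2cc(=O)c3c(OC)c(OC)c(OC)c(OCc4ccccc4)c3o2)cc1
A5 | alternative 2 | 3-(benzyloxy)-4,5,6-trimethoxy-2-[1-(4-methoxyphenyl)-2-oxoethoxy]benzaldehyde (racemate) | O=Cc1c(OC)c(OC)c(OC)c(OCc2ccccc2)c1OC(C=O)c1ccc(OC)cc1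
A6 | alternative 2 | trans-8-(benzyloxy)-3-hydroxy-5,6,7-trimethoxy-2-(4-methoxyphenyl)chroman-4-one (racemate, one enantiomer drawn) | O=C1[C@@H](O)[C@H](c2ccc(OC)cc2)Oc2c(OCc3ccccc3)c(OC)c(OC)c(OC)c21
A7 | alternative 3 | 2-(benzyloxy)-1-(4-methoxyphenyl)-3-(2,3,4,5-tetramethoxyphenyl)propane-1,3-dione | COc1ccc(C(=O)C(OCc2ccccc2)C(=O)c2cc(OC)c(OC)c(OC)c2OC)cc1
A8 | alternative 3 | 3-(benzyloxy)-5,8-dihydroxy-6,7-dimethoxy-2-(4-methoxyphenyl)-4H-chromen-4-one | COc1ccc(-c2oc3c(O)c(OC)c(OC)c(O)c3c(=O)c2OCc2ccccc2)cc1
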